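The pitfall in eta and delta is to take chain length as monomer charged over initiator charged, 20.0 and 6.67: the statistical zero of the scale.

| flask | free monomer | transfer agent | protic impurity | initiator | remark | time |
|---|---|---|---|---|---|---|
| ash | 0.20 M | 2 mM | 0.060 M | 3.1 mol% | run made earlier |  |
| alder | 0.20 M | 2 mM | 0.060 M | 12 mol% | run made earlier |  |
| eta | 0.20 M | 2.00 mM | 0.0600 M | 5 mol% |  | 80 min |
| delta | 0.20 M | 2.00 mM | 0.0600 M | 15 mol% |  | 80 min |

| run | time / min | monomer in chains / % | free monomer / % |
|---|---|---|---|
| ash | 4.00 | 24.2 | 49.2 |
| ash | 10.0 | 33.0 | 37.7 |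
| ash | 20.0 | 37.2 | 31.1 |
| ash | 30.0 | 36.4 | 29.3 |
| ash | 40.0 | 39.8 | 30.6 |
| ash | 60.0 | 39.2 | 28.2 |
| alder | 10.0 | 53.8 | 15.1 |
| alder | 20.0 | 57.9 | 11.1 |
| alder | 30.0 | 57.5 | 10.5 |
| alder | 40.0 | 59.4 | 10.0 |
| alder | 50.0 | 60.1 | 8.5 |
| alder | 60.0 | 58.1 | 8.9 |

(readings scatter by 1 percentage point)

- the average divides the monomer in chains by the number of chains begun, living and dead together
- the earlier runs do not show the number of chains; that part of a forecast is a guess

* which of the two ends with the longer chains by the average number of monomer units in a chain (chains begun, living or dead) ("neither" if they lie within 10%) (eta / delta / neither)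
* average number of monomer units in a chain (chains begun, living or dead) at the end, eta
* average number of monomer units in a chain (chains begun, living or dead) at the end, delta

But the earlier runs lose monomer. At its last reading the ash run lacks 32.6% of its charge from chains plus free monomer, and the alder run lacks 33.0%. The protic impurity is charged at 30.0% of the monomer, so one impurity appears to take one monomer.

So the ceiling length Λ is 14.0 for eta and 4.67 for delta: monomer charge less impurity charge, over initiator charge. It assumes one chain per initiator, which the runs do not show.

Free monomer also stalls, so a fill φ is needed: monomer in chains over that same difference. It reads 0.560 in the ash run and 0.830 in the alder run. Eta's loading lies between theirs and delta's lies above both. If φ keeps rising with loading, this reckoning puts eta between 7.84 and 11.6, and delta between 3.88 and 4.67. Eta's low end stands above delta's high end, so eta ends longer.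

The forecast also says eta, with 8.5 and 4.1, and adds: “The number of chains is a guess.”

The flask gives eta, at 9.34 against 4.22, so length over Λ, which is φ under one chain per initiator, is 0.667 in eta and 0.904 in delta.

    free monomer + initiator → living end + monomer in chains (k = 0.0840 M⁻¹ s⁻¹)
    free monomer + living end → monomer in chains + living end, rate k2*[living end]*[free monomer] (k = 0.480 M⁻¹ s⁻¹)
    living end + transfer agent → dead chain (kL = 0.230 M⁻¹ s⁻¹)
    living end + monomer in chains → dead end A (k = 0.0100 M⁻¹ s⁻¹)
    protic impurity + free monomer → quenched substrate (k = 0.0700 M⁻¹ s⁻¹)
    2 living end → dead end B (k = 0.900 M⁻¹ s⁻¹)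

The neighbouring flask is delta with 0.50 M of free monomer, the protic impurity standing at 0.120 equiv. Its Λ is 5.87, and delta's φ turns that into 5.30. The neighbour keeps a larger part of its charged free monomer than delta, 12.5% against 5.07%. Its length is 4.92.

All runs were generated by integration on assumed constants, and the scatter is random.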